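Colleague, you asked for a quick number on the new flask, so here is mine, with the road to it.

| setting | larch | cedar | flask |
|---|---|---|---|
| starting material | 0.25 M (in portions, 4) | 0.40 M (in portions, 4) | 0.18 M (in portions, 4) |
| partner | 0.18 M | 0.18 M | 0.180 M |
| protic impurity | 0.054 M | 0.054 M | 0.0540 M |
| initiator | 4.5 mM | 4.5 mM | 4.5 mM |
| remark | run made earlier; portions every 4.0 min | run made earlier; portions every 4.0 min | the portions of starting material follow each other after 4.0 min, the first at the start |
| time |  |  | 10 h |

- larch (time / h: target / %, starting material / %): 0.500: 61.5, 20.6; 0.667: 65.2, 13.4; 1.00: 68.6, 8.5; 1.50: 71.7, 6.3; 2.50: 71.7, 4.2; 4.00: 71.4, 4.8; 6.00: 71.2, 3.9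
- cedar (time / h: target / %, starting material / %): 0.333: 33.5, 53.5; 1.00: 43.5, 40.9; 1.50: 43.8, 39.5; 2.50: 44.6, 39.3; 4.00: 45.0, 41.2; 5.00: 44.1, 38.9; 6.00: 45.3, 40.1

(readings scatter by 0.5 percentage points)

- a species is counted by the starting material in it: one ended chains A counts as two
- steps under discussion: initiator -> 2 initiating radical; starting material + initiating radical -> capped initiator + first chain carrier; partner + first chain carrier -> target + second chain carrier; starting material + second chain carrier -> released group + first chain carrier; first chain carrier -> ended carrier; 2 first chain carrier -> ended chains A; 2 second chain carrier -> ended chains B; starting material + protic impurity -> quenched substrate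
- the reaction counts as stopped when no species that holds the starting material changes by six tenths of a point or more over the second half of the time

- which holds at 10 h: what has brought the reaction to rest, or that it has not come to rest (the partner has run out first / forward and back rates have come level / all of the starting material has reacted / it is still moving)
- the target standing at 10 h, as a percentage of the starting material charged
- amount of target if the flask were left three thousand times as long, in percent of the starting material charged

Start from the plateaus. Late target stands at 0.179 M in larch and 0.181 M in cedar, each close to [partner] = 0.18 M, so partner capped both runs. The flask is charged differently, and you need to know how much of the reacted starting material becomes target. Take the usable share, the target formed divided by the starting material consumed up to one reading. The units of time cancel in this ratio, but its value still belongs to the moment of its reading, so I name the reading I use.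

The larch reading at 0.500 h gives 0.775. The first cedar reading, at 0.333 h, gives 0.720, lower, at another moment and under another charge. The larch charge stands nearer the flask's, so I take larch as the guide. Target is then the smaller of share times charge and the partner charge. In the flask the share promises 0.139 M, less than [partner] = 0.180 M, so starting material is the limiting reagent. That is 77.5 % of the charge by my reckoning, and the flat late readings suggest the same figure for the long wait.

Your forecast agrees on the ending, all of the starting material has reacted, but says 87 % at 10 h and 87 % for the long wait, on the ground that “quenching is slow”.

The flask gives 80.6 % and 80.6 %: all of the starting material has reacted. Quenched substrate stands at 17.9 % of the charge. That puts the forecast 6.4 percentage points high and my reckoning 3.1 points low. With no starting material left, the flask's own usable share is 0.806, above the larch reading.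

    initiator → 2 initiating radical (k = 3.49 × 10⁻⁴ s⁻¹)
    starting material + initiating radical → capped initiator + first chain carrier (k = 2.56 × 10⁵ L mol⁻¹ s⁻¹)
    partner + first chain carrier → target + second chain carrier (k = 21300 L mol⁻¹ s⁻¹)
    starting material + second chain carrier → released group + first chain carrier (k = 21300 L mol⁻¹ s⁻¹)
    first chain carrier → ended carrier (k = 18.3 s⁻¹)
    2 first chain carrier → ended chains A (k = 2.00 × 10⁸ L mol⁻¹ s⁻¹)
    2 second chain carrier → ended chains B (k = 5.00 × 10⁷ L mol⁻¹ s⁻¹)
    starting material + protic impurity → quenched substrate (k = 0.0128 L mol⁻¹ s⁻¹)

Now cut [partner] to 0.045 M in the neighbour. The flask's share promises 0.145 M, more than that partner charge, so target should stop at 25.0 %. The computed neighbour gives 24.9 %, with 0.31 % of its partner and 40 % of its starting material left.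

The readings were generated by integration on assumed constants; noise was put on by code.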